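The oxepine ring (O1, C2–C7) is cut at its only double bond, C5=C6. Ring-closing metathesis of an acyclic 1,8-diene closes this seven-membered ring last. In the same operation it fixes the ring-cis geometry of the trisubstituted C5=C6 alkene, which an open-chain olefination would have to control. The fully substituted C2 serves as the turn element. The precursor is an (S)-configured tertiary ether carrying a but-3-enyl group on C2 and a 2-substituted allyl group on O1. Its C2 stereocentre comes from a copper–bis(oxazoline)-catalysed Mukaiyama aldol addition to an α-keto ester. Late allylic oxidation and one fluoride step finish the synthesis.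

Key step: step 9

Remark on the chemistry: the oxepine is numbered O1, C2 (quaternary, S), C3, C4, C5=C6, C7. But-3-enylmagnesium bromide is taken as a commercial THF solution. TBS = tert-butyldimethylsilyl.

Step 1
Reactants: 1 2-methylprop-2-en-1-ol; 2 1-bromo-3-methylbut-2-ene (prenyl bromide)
Product: 4 6-methyl-2-methylidenehept-5-en-1-ol, via dilithio dianion 3 (not isolated)
Conditions: n-BuLi (2.2 equiv), TMEDA, Et2O, 0 °C to rt; then 2, THF, −78 °C to rt; H2O
Reagents that add atoms: none
Why: Alkoxide-directed allylic lithiation gives a delocalised dianion whose carbon terminus should displace the primary allylic bromide (dianion alkylation, SN2); no stereocentre is formed.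

Step 2
Reactants: 4 6-methyl-2-methylidenehept-5-en-1-ol
Product: 5 2-(bromomethyl)-6-methylhepta-1,5-diene
Conditions: CBr4, PPh3, CH2Cl2, 0 °C
Reagents that add atoms: carbon tetrabromide BrC(Br)(Br)Br
Why: The Appel reaction converts the primary allylic alcohol into the bromide under neutral conditions that leave both alkenes untouched.

Step 3
Reactants: 6 oxalyl chloride; 7 2-(trimethylsilyl)ethanol
Product: 8 bis[2-(trimethylsilyl)ethyl] oxalate
Conditions: 7 (2.1 equiv), Et3N, CH2Cl2, 0 °C
Reagents that add atoms: none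
Why: Double acylation of the alcohol by the diacid chloride installs an ester that fluoride can remove at the end without hydroxide.

Step 4
Reactants: 8 bis[2-(trimethylsilyl)ethyl] oxalate; 9 but-3-enylmagnesium bromide
Product: 10 2-(trimethylsilyl)ethyl 2-oxohex-5-enoate
Conditions: 9 (1.0 equiv, slow addition), THF, −78 °C; 1 M HCl quench
Reagents that add atoms: none
Why: In this Grignard mono-addition to a dialkyl oxalate the tetrahedral magnesium adduct should persist at low temperature, so the α-keto ester appears only on quenching and is not attacked twice.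

Step 5
Reactants: 11 1-(2,5-dihydroxyphenyl)ethanone
Product: 12 1-[2,5-bis(tert-butyldimethylsilyloxy)phenyl]ethanone
Conditions: TBSCl (2.5 equiv), imidazole, DMF, rt to 45 °C
Reagents that add atoms: tert-butyldimethylsilyl chloride CC(C)(C)[Si](C)(C)Cl
Why: Silylation masks both phenols, the hydrogen-bonded ortho one included, as ethers that withstand Lewis acid, silver oxide, ruthenium and selenium dioxide and fall to fluoride.

Step 6
Reactants: 12 1-[2,5-bis(tert-butyldimethylsilyloxy)phenyl]ethanone
Product: 13 {1-[2,5-bis(tert-butyldimethylsilyloxy)phenyl]ethenyloxy}trimethylsilane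
Conditions: Me3SiOTf, Et3N, CH2Cl2, 0 °C
Reagents that add atoms: trimethylsilyl trifluoromethanesulfonate C[Si](C)(C)OS(=O)(=O)C(F)(F)F
Why: Soft enolisation of the methyl ketone gives its only possible silyl enol ether.

Step 7
Reactants: 10 2-(trimethylsilyl)ethyl 2-oxohex-5-enoate; 13 {1-[2,5-bis(tert-butyldimethylsilyloxy)phenyl]ethenyloxy}trimethylsilane
Product: 15 2-(trimethylsilyl)ethyl (2S)-2-{2-[2,5-bis(tert-butyldimethylsilyloxy)phenyl]-2-oxoethyl}-2-hydroxyhex-5-enoate, via trimethylsilyl ether 14 (not isolated)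
Conditions: Cu(OTf)2 (10 mol %), 2,2'-isopropylidenebis[(4S)-4-tert-butyl-2-oxazoline] (11 mol %), THF, −78 °C; then 1 M HCl, THF, 0 °C
Reagents that add atoms: none
Why: This is a catalytic enantioselective Mukaiyama aldol addition to an α-keto ester: the keto ester chelates divalent copper in a square-planar complex, the tert-butyl groups of the (S,S)-ligand shield the re face of the ketone, and si-face attack should set C2 as S (the ligand antipode would give R).

Step 8
Reactants: 15 2-(trimethylsilyl)ethyl (2S)-2-{2-[2,5-bis(tert-butyldimethylsilyloxy)phenyl]-2-oxoethyl}-2-hydroxyhex-5-enoate; 5 2-(bromomethyl)-6-methylhepta-1,5-diene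
Product: 16 2-(trimethylsilyl)ethyl (2S)-2-{2-[2,5-bis(tert-butyldimethylsilyloxy)phenyl]-2-oxoethyl}-2-[(6-methyl-2-methylidenehept-5-en-1-yl)oxy]hex-5-enoate
Conditions: 5 (3 equiv), Ag2O (3 equiv), 4 Å molecular sieves, toluene, dark, rt to 40 °C
Reagents that add atoms: none
Why: In this silver-oxide-promoted Williamson-type etherification silver activates the allylic bromide, and the fairly acidic α-hydroxy ester oxygen is alkylated without a free alkoxide, so retro-aldol cleavage is avoided and C2 is untouched.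

Step 9
Reactants: 16 2-(trimethylsilyl)ethyl (2S)-2-{2-[2,5-bis(tert-butyldimethylsilyloxy)phenyl]-2-oxoethyl}-2-[(6-methyl-2-methylidenehept-5-en-1-yl)oxy]hex-5-enoate
Product: 17 2-(trimethylsilyl)ethyl (2S)-2-{2-[2,5-bis(tert-butyldimethylsilyloxy)phenyl]-2-oxoethyl}-6-(4-methylpent-3-en-1-yl)-2,3,4,7-tetrahydrooxepine-2-carboxylate
Conditions: second-generation Grubbs catalyst RuCl2(=CHPh)(PCy3)(H2IMes) (5 mol %), 1,4-benzoquinone (10 mol %), CH2Cl2 (2 mM), reflux, argon sparge
Reagents that add atoms: none
Why: Ring-closing olefin metathesis proceeds through metallacyclobutanes: the ruthenium benzylidene first exchanges onto the unhindered monosubstituted but-3-enyl alkene (C5), the new alkylidene adds intramolecularly to the 1,1-disubstituted allyl-ether alkene (C6), and cycloreversion releases ethene and the C5=C6 bond. The closest known reaction type is the ring-closing metathesis of allyl alkenyl ethers to 2,3,4,7-tetrahydrooxepines bearing a trisubstituted double bond. The one ring formed, the seven-membered oxepine O1–C7, is closed by C5=C6 double-bond formation from a 1,8-diene. No stereocentre is created: C2 lies away from the reacting carbons and keeps its S configuration, and the C5=C6 geometry (C4 cis to C7) is dictated by the seven-membered ring, which cannot hold a trans alkene. The step needs chemoselectivity among three alkenes and cyclisation rather than oligomerisation: the trisubstituted 4-methylpent-3-enyl alkene is too hindered to compete and could only lead to a cyclobutene or a ten-membered ring, while the fully substituted C2 (gem-disubstituent effect) and high dilution favour closure. Removal of ethene should make the closure effectively irreversible, and benzoquinone suppresses ruthenium-hydride alkene migration.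

Step 10
Reactants: 17 2-(trimethylsilyl)ethyl (2S)-2-{2-[2,5-bis(tert-butyldimethylsilyloxy)phenyl]-2-oxoethyl}-6-(4-methylpent-3-en-1-yl)-2,3,4,7-tetrahydrooxepine-2-carboxylate
Product: 18 2-(trimethylsilyl)ethyl (2S)-2-{2-[2,5-bis(tert-butyldimethylsilyloxy)phenyl]-2-oxoethyl}-6-[(3E)-5-hydroxy-4-methylpent-3-en-1-yl]-2,3,4,7-tetrahydrooxepine-2-carboxylate
Conditions: SeO2 (0.3 equiv), t-BuOOH (3 equiv, decane solution), salicylic acid (0.1 equiv), CH2Cl2, 0 °C to rt, stopped at partial conversion
Reagents that add atoms: selenium dioxide O=[Se]=O (transfers the oxygen atom); tert-butyl hydroperoxide CC(C)(C)OO (re-oxidant and ultimate oxygen source)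
Why: In the selenium dioxide allylic oxidation (ene reaction, then [2,3]-sigmatropic shift) the electron-rich gem-dimethyl alkene should react before the ring alkene, which is deactivated by the allylic O1, and the envelope transition state places oxygen on the methyl group trans to the chain (E).

Step 11
Reactants: 18 2-(trimethylsilyl)ethyl (2S)-2-{2-[2,5-bis(tert-butyldimethylsilyloxy)phenyl]-2-oxoethyl}-6-[(3E)-5-hydroxy-4-methylpent-3-en-1-yl]-2,3,4,7-tetrahydrooxepine-2-carboxylate
Product: 19 (2S)-2-[2-(2,5-dihydroxyphenyl)-2-oxoethyl]-6-[(3E)-5-hydroxy-4-methylpent-3-en-1-yl]-2,3,4,7-tetrahydrooxepine-2-carboxylic acid (target)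
Conditions: n-Bu4NF (5 equiv), THF, argon, 0 °C to rt; cold 0.5 M HCl work-up
Reagents that add atoms: none
Why: Fluoride-induced desilylation cleaves both aryl silyl ethers at once and fragments the 2-(trimethylsilyl)ethyl ester into carboxylate, ethene and Me3SiF; the ortho-phenoxide formed first lowers the acidity of the ketone CH2, so C2 should stay intact.

Compound list
1 | 2-methylprop-2-en-1-ol | C=C(C)CO | starting material
2 | 1-bromo-3-methylbut-2-ene | CC(C)=CCBr | starting material
3 | lithium 2-(lithiomethyl)prop-2-en-1-olate (dilithio dianion of 1) | [Li]CC(=C)CO[Li] | intermediate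
4 | 6-methyl-2-methylidenehept-5-en-1-ol | OCC(=C)CCC=C(C)C | intermediate
5 | 2-(bromomethyl)-6-methylhepta-1,5-diene | BrCC(=C)CCC=C(C)C | intermediate
6 | oxalyl chloride | O=C(Cl)C(=O)Cl | starting material
7 | 2-(trimethylsilyl)ethanol | C[Si](C)(C)CCO | starting material
8 | bis[2-(trimethylsilyl)ethyl] oxalate | C[Si](C)(C)CCOC(=O)C(=O)OCC[Si](C)(C)C | intermediate
9 | but-3-enylmagnesium bromide | C=CCC[Mg]Br | starting material
10 | 2-(trimethylsilyl)ethyl 2-oxohex-5-enoate | C=CCCC(=O)C(=O)OCC[Si](C)(C)C | intermediate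
11 | 1-(2,5-dihydroxyphenyl)ethanone | CC(=O)c1cc(O)ccc1O | starting material
12 | 1-[2,5-bis(tert-butyldimethylsilyloxy)phenyl]ethanone | CC(=O)c1cc(O[Si](C)(C)C(C)(C)C)ccc1O[Si](C)(C)C(C)(C)C | intermediate
13 | {1-[2,5-bis(tert-butyldimethylsilyloxy)phenyl]ethenyloxy}trimethylsilane | C=C(O[Si](C)(C)C)c1cc(O[Si](C)(C)C(C)(C)C)ccc1O[Si](C)(C)C(C)(C)C | intermediate
14 | 2-(trimethylsilyl)ethyl (2S)-2-{2-[2,5-bis(tert-butyldimethylsilyloxy)phenyl]-2-oxoethyl}-2-(trimethylsilyloxy)hex-5-enoate | C=CCC[C@](CC(=O)c1cc(O[Si](C)(C)C(C)(C)C)ccc1O[Si](C)(C)C(C)(C)C)(C(=O)OCC[Si](C)(C)C)O[Si](C)(C)C | intermediate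
15 | 2-(trimethylsilyl)ethyl (2S)-2-{2-[2,5-bis(tert-butyldimethylsilyloxy)phenyl]-2-oxoethyl}-2-hydroxyhex-5-enoate | C=CCC[C@](CC(=O)c1cc(O[Si](C)(C)C(C)(C)C)ccc1O[Si](C)(C)C(C)(C)C)(C(=O)OCC[Si](C)(C)C)O | intermediate
16 | 2-(trimethylsilyl)ethyl (2S)-2-{2-[2,5-bis(tert-butyldimethylsilyloxy)phenyl]-2-oxoethyl}-2-[(6-methyl-2-methylidenehept-5-en-1-yl)oxy]hex-5-enoate | C=CCC[C@](CC(=O)c1cc(O[Si](C)(C)C(C)(C)C)ccc1O[Si](C)(C)C(C)(C)C)(C(=O)OCC[Si](C)(C)C)OCC(=C)CCC=C(C)C | intermediate
17 | 2-(trimethylsilyl)ethyl (2S)-2-{2-[2,5-bis(tert-butyldimethylsilyloxy)phenyl]-2-oxoethyl}-6-(4-methylpent-3-en-1-yl)-2,3,4,7-tetrahydrooxepine-2-carboxylate | CC(C)=CCCC1=CCC[C@](CC(=O)c2cc(O[Si](C)(C)C(C)(C)C)ccc2O[Si](C)(C)C(C)(C)C)(C(=O)OCC[Si](C)(C)C)OC1 | intermediate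
18 | 2-(trimethylsilyl)ethyl (2S)-2-{2-[2,5-bis(tert-butyldimethylsilyloxy)phenyl]-2-oxoethyl}-6-[(3E)-5-hydroxy-4-methylpent-3-en-1-yl]-2,3,4,7-tetrahydrooxepine-2-carboxylate | C/C(=C\CCC1=CCC[C@](CC(=O)c2cc(O[Si](C)(C)C(C)(C)C)ccc2O[Si](C)(C)C(C)(C)C)(C(=O)OCC[Si](C)(C)C)OC1)CO | intermediate
19 | (2S)-2-[2-(2,5-dihydroxyphenyl)-2-oxoethyl]-6-[(3E)-5-hydroxy-4-methylpent-3-en-1-yl]-2,3,4,7-tetrahydrooxepine-2-carboxylic acid | C/C(=C\CCC1=CCC[C@](CC(=O)c2cc(O)ccc2O)(C(=O)O)OC1)CO | target

Total step count: 11
Longest linear sequence: 7 steps (steps 5, 6, 7, 8, 9, 10, 11)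

Steps most likely to fail

Step 8. The hindered tertiary hydroxyl may be alkylated too slowly, so that retro-aldol cleavage or dehydration of the β-hydroxy ketone takes over. The fallback brings in C7 at the aldehyde level and sets out from 4 and 14.
- Alcohol 4 is oxidised with MnO2 (CH2Cl2, rt) to 6-methyl-2-methylidenehept-5-enal F1.
- Silyl ether 14 is isolated from step 7 by leaving out the acid treatment. It is combined with F1 and Et3SiH under catalytic Me3SiOTf (CH2Cl2, −78 °C).
- This reductive etherification runs through the silylated hemiacetal and its allyl-stabilised oxocarbenium ion and needs no alkoxide. It comes back to the route at 16.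

Step 10. Oxidation may also strike the allylic positions of the ring alkene, or run on from the alcohol to the enal. The fallback carries the oxygen in from the start. It sets out from dianion 3 and from 15 and comes back to the route at 19.
- Commercial 2-methyl-2-vinyloxirane is opened with TiCl4 (CH2Cl2, −85 °C) to (2E)-4-chloro-2-methylbut-2-en-1-ol F2.
- F2 is silylated (TBSCl, imidazole) to its TBS ether F3.
- Dianion 3 is alkylated with F3 to give (5E)-7-(tert-butyldimethylsilyloxy)-6-methyl-2-methylidenehept-5-en-1-ol F4.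
- The Appel reaction converts F4 into the allylic bromide F5.
- Etherification of 15 with F5 under the conditions of step 8 gives the silyloxy diene F6.
- Ring-closing metathesis as in step 9 gives the silyloxy oxepine F7.
- The fluoride treatment of step 11 removes all four silicon groups of F7 and gives 19.

Step 11. Basic fluoride may enolise the ketone and open the ring by retro-oxa-Michael elimination of O1, with loss of the C2 configuration on re-closure. The fallback sets out from 18, separates the two kinds of silicon group and avoids base.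
- Et3N·3HF (MeCN, 0 °C) removes only the aryl silyl ethers and gives the hydroquinone 2-(trimethylsilyl)ethyl ester F8.
- The ester is then cleaved by acid (CF3CO2H, CH2Cl2, 0 °C; β-silyl-assisted loss of ethene).
- A brief aqueous NaHCO3 wash followed by a pH 3 work-up hydrolyses the silyl trifluoroacetate and any allylic trifluoroacetate. This comes back to the route at 19.

Further compounds
F1 | step 8 | 6-methyl-2-methylidenehept-5-enal | C=C(C=O)CCC=C(C)C
F2 | step 10 | (2E)-4-chloro-2-methylbut-2-en-1-ol | C/C(=C\CCl)CO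
F3 | step 10 | tert-butyl{[(2E)-4-chloro-2-methylbut-2-en-1-yl]oxy}dimethylsilane | C/C(=C\CCl)CO[Si](C)(C)C(C)(C)C
F4 | step 10 | (5E)-7-(tert-butyldimethylsilyloxy)-6-methyl-2-methylidenehept-5-en-1-ol | C/C(=C\CCC(=C)CO)CO[Si](C)(C)C(C)(C)C
F5 | step 10 | {[(2E)-6-(bromomethyl)-2-methylhepta-2,6-dien-1-yl]oxy}(tert-butyl)dimethylsilane | C/C(=C\CCC(=C)CBr)CO[Si](C)(C)C(C)(C)C
F6 | step 10 | 2-(trimethylsilyl)ethyl (2S)-2-{2-[2,5-bis(tert-butyldimethylsilyloxy)phenyl]-2-oxoethyl}-2-{[(5E)-7-(tert-butyldimethylsilyloxy)-6-methyl-2-methylidenehept-5-en-1-yl]oxy}hex-5-enoate | C=CCC[C@](CC(=O)c1cc(O[Si](C)(C)C(C)(C)C)ccc1O[Si](C)(C)C(C)(C)C)(C(=O)OCC[Si](C)(C)C)OCC(=C)CC/C=C(\C)CO[Si](C)(C)C(C)(C)C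
F7 | step 10 | 2-(trimethylsilyl)ethyl (2S)-2-{2-[2,5-bis(tert-butyldimethylsilyloxy)phenyl]-2-oxoethyl}-6-[(3E)-5-(tert-butyldimethylsilyloxy)-4-methylpent-3-en-1-yl]-2,3,4,7-tetrahydrooxepine-2-carboxylate | C/C(=C\CCC1=CCC[C@](CC(=O)c2cc(O[Si](C)(C)C(C)(C)C)ccc2O[Si](C)(C)C(C)(C)C)(C(=O)OCC[Si](C)(C)C)OC1)CO[Si](C)(C)C(C)(C)C
F8 | step 11 | 2-(trimethylsilyl)ethyl (2S)-2-[2-(2,5-dihydroxyphenyl)-2-oxoethyl]-6-[(3E)-5-hydroxy-4-methylpent-3-en-1-yl]-2,3,4,7-tetrahydrooxepine-2-carboxylate | C/C(=C\CCC1=CCC[C@](CC(=O)c2cc(O)ccc2O)(C(=O)OCC[Si](C)(C)C)OC1)CO
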